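I take the fraction of the charge as my unit, and I read every amount in it. The question is what a flask holds at the end, so I look for a rule that connects the readings late in a run. Two exchanges in a row pass through complex with one exchanged, which nobody read. I guess its fraction as the geometric mean of its neighbours, and I count two ligands spent per complex with two exchanged.

| setting | theta | eta | delta | winter | dusk | summer |
|---|---|---|---|---|---|---|
| starting complex | 0.050 M | 0.050 M | 0.050 M | 0.050 M | 0.050 M | 0.050 M (fed, over 20 min) |
| incoming ligand | 0.050 M | 0.025 M | 0.038 M | 0.0500 M (fed, over 20 min) | 0.0500 M | 0.0500 M |
| leaving ligand | 0.050 M | 0.050 M | 0.050 M | 0.0500 M | 0.0500 M | 0.0500 M |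
| remark | run made earlier | run made earlier | run made earlier | all else is in the flask from the start; the feed brings no volume worth counting | everything together at the start | all else is in the flask from the start; the feed brings no volume worth counting |
| time |  |  |  | 25 min | 25 min | 25 min |

| run | time / min | complex with two exchanged / % | starting complex / % |
|---|---|---|---|
| theta | 2.00 | 14.3 | 26.4 |
| theta | 6.00 | 14.2 | 16.7 |
| theta | 12.0 | 12.7 | 11.8 |
| theta | 20.0 | 11.7 | 8.2 |
| theta | 25.0 | 11.1 | 7.9 |
| eta | 2.00 | 6.2 | 30.8 |
| eta | 5.00 | 5.9 | 19.6 |
| eta | 10.0 | 5.2 | 12.0 |
| eta | 15.0 | 4.6 | 9.1 |
| eta | 20.0 | 4.0 | 7.9 |
| delta | 4.00 | 10.3 | 21.2 |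
| delta | 8.00 | 9.6 | 14.4 |
| delta | 12.0 | 9.2 | 11.6 |
| delta | 15.0 | 8.4 | 10.4 |
| delta | 20.0 | 7.9 | 8.4 |

(scatter of a reading: 0.3 percentage points)



- the flask with the highest amount of complex with two exchanged, in percent of the starting complex charged ("all alike" if they lie within 1.5 percentage points) (winter / dusk / summer / all alike)
- final complex with two exchanged, as a percentage of the starting complex charged, in winter
- final complex with two exchanged, as a percentage of the starting complex charged, in dusk
- final complex with two exchanged, as a percentage of the starting complex charged, in summer

My quantity is the balance quotient, the reaction quotient of the double exchange: the fraction of complex with two exchanged over the fraction of starting complex, times the square of leaving ligand over incoming ligand. Each line gives the bare ratio, then the quotient.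

theta, 12.0 min: 1.08, 5.24

theta, 25.0 min: 1.41, 5.19

eta, 20.0 min: 0.506, 4.94

Down the theta lines the bare ratio climbs, yet the quotient stays put. The eta line has a lower ratio than the last theta line, yet its quotient lies close by. So I treat the exchange as an equilibrium, and I carry the mean of these readings, 5.13, as the balance quotient.

My figure for complex with two exchanged at the end is then the quotient times the square of incoming over leaving ligand times the starting complex left. From eta, I read a second-order loss of 0.820 min⁻¹. With that loss I reckon winter's starting complex at the end at 4.65%. For summer I assume that feed equals loss when the feed ends, and that the starting complex then decays, which I reckon gives 12.3% at the end. Assuming ligand spending near theta's, I commit to 7.10% for winter and 15.3% for summer.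

The forecast names summer, with 20% for winter, 11.2% for dusk and 30% for summer. Its ground: “Feeding the complex into excess ligand suppresses the second-order loss and favours double exchange most”. My figures are lower than its figures for winter and for summer.

The flasks end at 7.09% in winter, 11.2% in dusk and 13.3% in summer, so summer holds most. Winter ends with 2.56% of starting complex, and with 78.8% of incoming ligand and 121% of leaving ligand, each of its own charge. The balance quotient turns those into 5.54% for winter, somewhat less than the flask holds.

    starting complex + incoming ligand ⇌ leaving ligand + complex with one exchanged (K = 2.80, k = 0.410 M⁻¹ s⁻¹)
    complex with one exchanged + incoming ligand ⇌ leaving ligand + complex with two exchanged (K = 2.30, k = 1.10 M⁻¹ s⁻¹)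
    complex with two exchanged ⇌ isomer of the product (K = 0.160, k = 0.00570 s⁻¹)
    2 starting complex → self-condensation product (k = 0.140 M⁻¹ s⁻¹)

Take a flask like winter with 0.013 M of leaving ligand. It ends with 1.28% of starting complex, and the balance quotient with its ligand amounts gives 9.27%. That flask holds 11.8%, again more than the quotient gives.

(The numbers in the tables come from a simulation for substances that don't exist.)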